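Choose first which setting to move, the reagent charge or its transfer, and count turnovers to make that choice. The summer run is the flask asked about, followed so far.

| setting | summer | dusk | flask |
|---|---|---|---|
| substrate | 16 mM | 16 mM | 16 mM |
| reagent in the second phase | 19.2 mM | 13 mM | 19.2 mM |
| remark | the very flask that is asked about, followed so far | run made earlier |  |
| time |  |  | 25 min |
| volume of the second phase over the first |  |  | 0.25 |

| run | time / min | target / % | substrate / % |
|---|---|---|---|
| summer | 0.833 | 1.9 | 97.2 |
| summer | 1.33 | 2.4 | 96.1 |
| summer | 2.00 | 5.5 | 94.6 |
| summer | 3.00 | 5.7 | 93.8 |
| summer | 4.00 | 9.3 | 93.2 |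
| summer | 6.00 | 13.4 | 87.9 |
| summer | 10.0 | 17.5 | 79.0 |
| dusk | 1.33 | 1.8 | 98.8 |
| dusk | 3.00 | 5.6 | 95.9 |
| dusk | 4.00 | 5.1 | 94.2 |
| dusk | 6.00 | 9.2 | 91.4 |
| dusk | 8.00 | 11.5 | 88.7 |
| dusk | 10.0 | 14.4 | 86.5 |

(each reading ± 1 percentage point)

- in the second phase: reagent in the second phase; everything else is in the first
- charges count per volume of the first phase; a concentration in a rate is the amount of a species over the volume of its own phase; every rate counts per litre of the first phase
- the earlier runs hold the two phases in the same ratio of volumes as the flask asked about

- ochre: doubling the amount of reagent in the second phase, all else as stated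
- teal: doubling the transfer coefficient of the reagent in the second phase, all else as stated

* the target standing at 25 min, as a percentage of the substrate charged
* the change that raises the amount of target at 25 min, in percent of the substrate charged most ("none" if none brings more than 2 percentage points) (ochre / teal / none)
* amount of target at 25 min, in percent of the substrate charged, after teal

**First instants.** The summer run already reads 1.9% target at 0.833 min, and no lag shows. I therefore take the transfer time of the reagent as no longer than that first reading, which gives the flask about 30.0 transfer turnovers in 25 min.

**Middle.** Let s be the fraction of substrate left, t the time, and k an apparent first-order constant for substrate loss, read at the last summer reading. Let f be the target formed per substrate lost, read at the same point.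

k = −ln(s)/t = 0.0236 min⁻¹

f = 0.833

n = k × 25 min = 0.589

Call n the turnover count, the number of substrate lifetimes that fit into the time. The dusk run reads k = 0.0145 min⁻¹, a ratio of 1.63 against 1.48 in charge, so I let k follow the charge.

**End.** My reckoning for the flask is:

substrate left = exp(−n) = 55.5%

target = f × substrate lost = 37.1%

Counting one reagent per substrate lost, that reckoned loss leaves 12.1 mM of the reagent charge. The transfer turns over far more often than the substrate, so I expect teal to stay near 37.1%. Ochre doubles n and reckons to 57.7%.

The forecast says 40%, ochre and 57% after teal, noting that "The runs barely separate these regimes". We agree on the choice of change and differ on teal.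

The flask gives 34.1%; ochre adds 13 percentage points, and teal gives 34.2%.

    reagent in the reaction phase ⇌ reagent in the second phase, rate k1*([reagent in the reaction phase] - [reagent in the second phase]/K1) per volume of the first phase (partition coefficient = 1.80, kL = 0.0220 s⁻¹)
    substrate + reagent in the reaction phase → target (k = 0.0320 M⁻¹ s⁻¹)
    reagent in the reaction phase + target → over-reacted product (k = 0.0170 M⁻¹ s⁻¹)

At 25.0 min the flask holds 60.7% substrate against the reckoned 55.5%, with reagent in the reaction phase down from 12.6 mM at 2.50 min to 8.33 mM and over-reacted product at 5.15%. Read at 15 min, the same flask counts n = 0.354, which reckons to 70.2% substrate and 24.8% target. That flask holds 72% substrate and 25.3% target.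

(The data come from a simulation for an exercise; noise was put on by code.)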